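## Retrosynthetic overview

1. Atom numbers follow the target SMILES. Ring A = C7–C8–C9–C10–C20, ring B = C10–C20–C14–C16–C17–C18, ring C = lactone C10–C11–O13–C14–C20, ring D = C5–C21–C22–C23–C25–C28. "Top" is the face of ring B that carries C11, O13, H20 and the C18 bromine.
2. The strategy rests on one feature. O13 sits on the methyl-bearing C14 of ring B, syn-axial (1,3) to carboxyl carbon C11 on quaternary C10. O13–C14 is therefore cut back to the axial C14–H bond of cis-hydrindanone bromo acid 10.
3. Late cuts are C5–OAc (acetylation after trans-diaxial Markovnikov hydration of C5=C21), C5–C6 (B-alkyl Suzuki–Miyaura coupling with ring D enol triflate 20) and C7–H (convex-face hydroboration of C7=C6H2, made from ketone 11).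
4. In acid 10, C18–Br comes from C18–B by a radical exchange, and ring B comes from an endo Diels–Alder reaction (bonds C10–C18 and C14–C20). Ring D comes from a 6-endo bromine-atom-transfer cyclisation (C21–C22, C23–Br) followed by resolution.
5. Ring order: A (purchased), then B (cycloaddition), then C (C–H lactonisation, last ring of the core). Ring D is built separately and joined afterwards.

Key step: step 7

Assumption: the catalyst enantiomer in step 3 is chosen to deliver 6; the sense of induction is to be checked on crystalline 9 (bromine anomalous dispersion).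

## Route

Step 1
Reactants: 1 3-oxocyclopent-1-ene-1-carboxylic acid
Product: 2 tert-butyl 3-oxocyclopent-1-ene-1-carboxylate
Conditions: Cl3CC(=NH)OtBu (2 equiv), BF3·OEt2 (cat.), CH2Cl2/cyclohexane, rt
Reagents that add atoms: tert-butyl 2,2,2-trichloroacetimidate, CC(C)(C)OC(=N)C(Cl)(Cl)Cl
Why: Acid-catalysed O-alkylation of a carboxylic acid by a trichloroacetimidate needs no base on the enone, and the tert-butyl ester is chosen because this ester ends up axial on quaternary C10 next to a bromide, where saponification of a methyl ester is unrealistic but acidolysis is easy.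

Step 2
Reactants: 3 (E)-but-2-enal (crotonaldehyde); 4 2-(dichloromethyl)-4,4,5,5-tetramethyl-1,3,2-dioxaborolane
Product: 5 4,4,5,5-tetramethyl-2-[(1E,3E)-penta-1,3-dien-1-yl]-1,3,2-dioxaborolane
Conditions: CrCl2 (8 equiv), LiI (4 equiv), THF, rt
Reagents that add atoms: none
Why: In this Takai–Utimoto-type olefination divalent chromium reduces 4 to a geminal dichromium boryl species that adds to the aldehyde and eliminates to the (E)-alkenylboronate, while the (E)-alkene of 3 is untouched, so the (1E,3E)-diene needed for a cis C15/boron relationship results.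

Step 3
Reactants: 2 tert-butyl 3-oxocyclopent-1-ene-1-carboxylate; 5 dienylboronate
Product: 6 tert-butyl (3aR,4S,7R,7aR)-7-methyl-1-oxo-4-(4,4,5,5-tetramethyl-1,3,2-dioxaborolan-2-yl)-1,2,3,4,7,7a-hexahydro-3aH-indene-3a-carboxylate
Conditions: 3,3-diphenyl-1-(2-methylphenyl)tetrahydro-1H,3H-pyrrolo[1,2-c][1,3,2]oxazaborole protonated by (CF3SO2)2NH (20 mol %, the catalyst enantiomer that delivers the drawn configuration), 5 (1.5 equiv), CH2Cl2, −40 to −20 °C
Reagents that add atoms: none
Why: In this cationic-oxazaborolidine-catalysed Diels–Alder reaction the acid binds the more basic ring ketone, so C10 (β to it) bonds to the diene terminus remote from the methyl donor (boron-bearing C18) and C20 bonds to C14; the (E,E)-diene places C15 and boron cis, the ketone-endo transition state (bulky ester exo) places both cis to ring A, the cyclic dienophile gives the cis ring fusion, and the catalyst selects the enone face that sets 10R and 20R.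

Step 4
Reactants: 6 Diels–Alder adduct
Product: 7 tert-butyl (3aR,4S,7R,7aR)-7-methyl-1-oxo-4-(4,4,5,5-tetramethyl-1,3,2-dioxaborolan-2-yl)octahydro-3aH-indene-3a-carboxylate
Conditions: H2 (1 atm), Pd/C (10 wt %), EtOAc, rt
Reagents that add atoms: none
Why: Heterogeneous hydrogenation of the cis-disubstituted C16=C17 alkene creates no stereocentre, leaves ketone, ester and C–B bond alone, and removes the allylic unsaturation so that step 5 runs through a localised C18 radical.

Step 5
Reactants: 7 saturated pinacol boronate
Product: 9 tert-butyl (3aR,4R,7R,7aR)-4-bromo-7-methyl-1-oxooctahydro-3aH-indene-3a-carboxylate, via catechol boronate 8 (not isolated)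
Conditions: PhSO2Br (1.5 equiv), 2-methoxy-1,3,2-benzodioxaborole (0.3 equiv), di-tert-butyl hyponitrite (5 mol %), benzene, 70 °C
Reagents that add atoms: benzenesulfonyl bromide, O=S(=O)(Br)c1ccccc1; 2-methoxy-1,3,2-benzodioxaborole, COB1Oc2ccccc2O1 (atoms only in 8)
Why: In this deboronative radical-chain bromination of a pinacol boronic ester (in situ boron transesterification, homolytic substitution at boron by PhSO2•, bromine transfer from PhSO2Br) ketone and ester are tolerated, which an aryllithium ate-complex route would not allow, and the C18 radical should be brominated from the top, equatorial direction because the axial approach is blocked by syn-axial C7, giving the equatorial bromide cis to C11 (net inversion relative to C–B).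

Step 6
Reactants: 9 bromo keto ester
Product: 10 (3aR,4R,7R,7aR)-4-bromo-7-methyl-1-oxooctahydro-3aH-indene-3a-carboxylic acid
Conditions: CF3CO2H/CH2Cl2 (1:2), 0 °C to rt
Reagents that add atoms: none
Why: Acidolysis of the tert-butyl ester needs no base, so the bromide, epimerisable C20 and the ketone are left alone, and the γ-keto acid cannot close to a pseudo-acid because C11 and C7 are antiperiplanar across C10–C20.

Step 7
Reactants: 10 cis-hydrindanone bromo acid
Product: 11 bromolactone core ketone, (10R,14S,18R,20S): cis-hydrindan-7-one with the C11(=O)–O13 bridge from C10 to C14 on the top face, equatorial C18–Br cis to C11, C15 on the bottom face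
Conditions: Mn(CF3SO3)2((S,S)-pdp) (2 mol %; pdp = N,N'-bis(2-pyridylmethyl)-2,2'-bipyrrolidine), H2O2 (50 % aq, 2 equiv, syringe pump over 1 h), CF3CH2OH, 0 °C
Reagents that add atoms: none
Why: The acid of 10 binds to manganese and assists heterolysis of bound H2O2 to a formally pentavalent manganese oxo carboxylate, which abstracts the axial C14–H (1,7-hydrogen-atom transfer) and hands the bound carboxylate oxygen to the short-lived tertiary radical before it can reorganise. The closest known reaction type is the carboxylic-acid-directed γ-C–H lactonisation with H2O2 under bis(amine)bis(pyridine) manganese or iron catalysis, established at tertiary and secondary sites with retention. Ring C (C10–C11–O13–C14–C20) closes by O13–C14 bond formation between two syn-axial positions of ring B, a five-membered closure that turns ring B into a 6-oxabicyclo[3.2.1]octan-7-one and is trans-fused to ring A, so some strain has to be paid. C14 is not a new stereocentre but becomes quaternary with retention, since oxygen arrives on the face that hydrogen leaves and C15 stays equatorial (the descriptor changes from R to S by priority only). Site selectivity among the γ positions C7, C8, C14 and C17 is needed: C7 carries no hydrogen, C8–H is α to the ketone, C17–H lies next to CHBr, and only C14–H is tertiary and held against C11 in the chair with C15 and Br equatorial, the flipped chair being excluded by a syn-axial C9/C15 contact. Slow peroxide addition at 0 °C should keep Baeyer–Villiger oxidation of the cyclopentanone behind, and a neutral work-up avoids enolisation of 11 at C20.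

Step 8
Reactants: 11 bromolactone core ketone
Product: 12 C7 exocyclic methylene lactone, (10R,14S,18R,20S)
Conditions: Zn, CH2Br2, TiCl4 (reagent pre-formed in THF, 0–5 °C); then 11, CH2Cl2, 0 °C to rt
Reagents that add atoms: dibromomethane, BrCBr
Why: The Lombardo methylenation uses a non-basic geminal dizinc/titanium reagent that attacks ketones but not lactones at or below room temperature, and so avoids methylenation of C11, epimerisation at C20 to the less strained trans-hydrindane, and E1cB loss of the β-acyloxy group O13.

Step 9
Reactants: 13 4-methylpent-3-en-2-one (mesityl oxide)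
Product: 14 4,4-dimethylhex-5-en-2-one
Conditions: CH2=CHMgBr (1.3 equiv), CuBr·SMe2 (10 mol %), THF, −30 to 0 °C; 1 M HCl work-up
Reagents that add atoms: vinylmagnesium bromide, C=C[Mg]Br
Why: Copper-catalysed conjugate addition of a vinyl Grignard reagent to a β,β-disubstituted enone builds quaternary C25 with both methyl groups, and no stereocentre is formed.

Step 10
Reactants: 14 4,4-dimethylhex-5-en-2-one
Product: 16 1-bromo-4,4-dimethylhex-5-en-2-one, via silyl enol ether 15 (not isolated)
Conditions: LiN(iPr)2, THF, −78 °C; Me3SiCl; then N-bromosuccinimide, THF, 0 °C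
Reagents that add atoms: N-bromosuccinimide, O=C1CCC(=O)N1Br; chlorotrimethylsilane, C[Si](C)(C)Cl (atoms only in 15)
Why: Kinetic deprotonation takes the methyl group (C21) because the other α-carbon C28 is neopentylic, and electrophilic bromination of the silyl enol ether is far faster than attack of the reagent on the monosubstituted alkene.

Step 11
Reactants: 16 1-bromo-4,4-dimethylhex-5-en-2-one
Product: 17 rac-4-bromo-3,3-dimethylcyclohexan-1-one
Conditions: CuBr (20 mol %), tris(2-pyridylmethyl)amine (20 mol %), ClCH2CH2Cl, 80 °C
Reagents that add atoms: none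
Why: In this copper-catalysed atom-transfer radical cyclisation (Kharasch type) monovalent copper abstracts bromine, the planar 2-oxohex-5-enyl radical closes 6-endo (C21–C22; the 5-exo path is disfavoured by the in-ring carbonyl and by quaternary C25 next to C23, and closure is helped by the Thorpe–Ingold effect) and CuBr2 returns bromine to the C23 radical, which places bromine on the neopentylic carbon without a substitution step; the product is racemic.

Step 12
Reactants: 17 rac-4-bromo-3,3-dimethylcyclohexan-1-one
Product: 18 (R)-4-bromo-3,3-dimethylcyclohexan-1-one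
Conditions: preparative SFC, amylose tris(3,5-dimethylphenylcarbamate) phase, CO2/iPrOH
Reagents that add atoms: none
Why: Chromatographic resolution on a chiral phase fixes C23, because invertive displacement at this neopentylic secondary carbon is not dependable, and the (R) antipode is assigned by bromine anomalous dispersion on a crystalline hydrazone.

Step 13
Reactants: 18 (R)-4-bromo-3,3-dimethylcyclohexan-1-one
Product: 20 (R)-4-bromo-5,5-dimethylcyclohex-1-en-1-yl trifluoromethanesulfonate, via lithium enolate 19 (not isolated)
Conditions: LiN(SiMe3)2 (1.05 equiv), THF, −78 °C; N-(5-chloropyridin-2-yl)bis(trifluoromethanesulfonimide), −78 °C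
Reagents that add atoms: N-(5-chloropyridin-2-yl)bis(trifluoromethanesulfonimide), FC(F)(F)S(=O)(=O)N(c1ccc(Cl)cn1)S(=O)(=O)C(F)(F)F; lithium hexamethyldisilazide, [Li]N([Si](C)(C)C)[Si](C)(C)C (lithium only in 19)
Why: Kinetic enolisation and O-triflation occur at C21, away from neopentylic C28, and trapping at −78 °C together with the hindered backside of C23 should suppress cyclopropane formation by the γ-bromo enolate, so C23 is untouched.

Step 14
Reactants: 12 exocyclic methylene lactone; 20 ring D enol triflate
Product: 22 coupled C5=C21 alkene, (7R,10R,14S,18R,20S,23R), via alkylborane 21 (not isolated)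
Conditions: 12, 9-BBN-H (1.5 equiv), THF, 0 °C to rt; then H2O, 20, PdCl2(dppf) (5 mol %; dppf = 1,1'-bis(diphenylphosphino)ferrocene), AsPh3 (5 mol %), Cs2CO3, DMF, rt
Reagents that add atoms: 9-borabicyclo[3.3.1]nonane, B1C2CCCC1CCC2 (boron residue only in 21)
Why: In this hydroboration/B-alkyl Suzuki–Miyaura sequence the bulky borane puts boron on C6 and hydrogen on C7 from the convex face of ring A (the face of H20; the other face lies under ring B next to quaternary C14), which sets 7R with C6 on the concave side, and zerovalent palladium inserts only into the vinyl C–OTf bond while the secondary neopentylic bromides and the lactone survive the room-temperature base.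

Step 15
Reactants: 22 coupled alkene
Product: 24 tertiary alcohol, (5R,7R,10R,14S,18R,20S,23R), via organomercurial 23 (not isolated)
Conditions: Hg(OAc)2, THF/H2O (1:1), rt; then NaBH4, 0 °C; work-up at pH 4
Reagents that add atoms: water, O; mercury diacetate, CC(=O)O[Hg]OC(C)=O (atoms only in 23)
Why: Oxymercuration–demercuration gives Markovnikov anti addition through a chair-like trans-diaxial opening (Fürst–Plattner rule) with water axial at tertiary C5 and HgOAc axial at C21, and only the half-chair with equatorial C23–Br avoids a syn-diaxial Hg/Br contact, so oxygen should enter cis to the bromine (5R, CH2 equatorial) before NaBH4 replaces mercury by hydrogen; the acidic work-up re-closes any opened lactone.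

Step 16
Reactants: 24 tertiary alcohol
Product: 25 target CNP0133010.1, (5R,7R,10R,14S,18R,20S,23R)
Conditions: Ac2O (5 equiv), 4-(dimethylamino)pyridine (1 equiv), Et3N, CH2Cl2, 40 °C
Reagents that add atoms: acetic anhydride, CC(=O)OC(C)=O
Why: Acylation through the N-acetylpyridinium ion is the standard way to esterify hindered tertiary alcohols, does not break C5–O so the configuration is kept, and is tolerated by the lactone and the equatorial bromides.

## Compound list

1 | 3-oxocyclopent-1-ene-1-carboxylic acid | O=C1C=C(C(=O)O)CC1 | starting material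
2 | tert-butyl 3-oxocyclopent-1-ene-1-carboxylate | CC(C)(C)OC(=O)C1=CC(=O)CC1 | intermediate
3 | (E)-but-2-enal | C/C=C/C=O | starting material
4 | 2-(dichloromethyl)-4,4,5,5-tetramethyl-1,3,2-dioxaborolane | ClC(Cl)B1OC(C)(C)C(C)(C)O1 | starting material
5 | 4,4,5,5-tetramethyl-2-[(1E,3E)-penta-1,3-dien-1-yl]-1,3,2-dioxaborolane | C/C=C/C=C/B1OC(C)(C)C(C)(C)O1 | intermediate
6 | tert-butyl (3aR,4S,7R,7aR)-7-methyl-1-oxo-4-(pinacolboryl)-1,2,3,4,7,7a-hexahydro-3aH-indene-3a-carboxylate | O=C1CC[C@@]2(C(=O)OC(C)(C)C)[C@@H](B3OC(C)(C)C(C)(C)O3)C=C[C@@H](C)[C@@H]12 | intermediate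
7 | tert-butyl (3aR,4S,7R,7aR)-7-methyl-1-oxo-4-(pinacolboryl)octahydro-3aH-indene-3a-carboxylate | O=C1CC[C@@]2(C(=O)OC(C)(C)C)[C@@H](B3OC(C)(C)C(C)(C)O3)CC[C@@H](C)[C@@H]12 | intermediate
8 | catechol boronate corresponding to 7 | O=C1CC[C@@]2(C(=O)OC(C)(C)C)[C@@H](B3Oc4ccccc4O3)CC[C@@H](C)[C@@H]12 | intermediate
9 | tert-butyl (3aR,4R,7R,7aR)-4-bromo-7-methyl-1-oxooctahydro-3aH-indene-3a-carboxylate | O=C1CC[C@@]2(C(=O)OC(C)(C)C)[C@H](Br)CC[C@@H](C)[C@@H]12 | intermediate
10 | (3aR,4R,7R,7aR)-4-bromo-7-methyl-1-oxooctahydro-3aH-indene-3a-carboxylic acid | O=C1CC[C@@]2(C(=O)O)[C@H](Br)CC[C@@H](C)[C@@H]12 | intermediate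
11 | bromolactone core ketone, (10R,14S,18R,20S) | O=C1CC[C@@]23C(=O)O[C@@](C)(CC[C@H]2Br)[C@@H]13 | intermediate
12 | C7 exocyclic methylene lactone, (10R,14S,18R,20S) | C=C1CC[C@@]23C(=O)O[C@@](C)(CC[C@H]2Br)[C@@H]13 | intermediate
13 | 4-methylpent-3-en-2-one | CC(C)=CC(C)=O | starting material
14 | 4,4-dimethylhex-5-en-2-one | CC(=O)CC(C)(C)C=C | intermediate
15 | [(4,4-dimethylhexa-1,5-dien-2-yl)oxy]trimethylsilane | C=C(O[Si](C)(C)C)CC(C)(C)C=C | intermediate
16 | 1-bromo-4,4-dimethylhex-5-en-2-one | BrCC(=O)CC(C)(C)C=C | intermediate
17 | rac-4-bromo-3,3-dimethylcyclohexan-1-one | O=C1CCC(Br)C(C)(C)C1 | intermediate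
18 | (R)-4-bromo-3,3-dimethylcyclohexan-1-one | O=C1CC[C@@H](Br)C(C)(C)C1 | intermediate
19 | lithium (R)-4-bromo-5,5-dimethylcyclohex-1-en-1-olate | [Li]OC1=CC[C@@H](Br)C(C)(C)C1 | intermediate
20 | (R)-4-bromo-5,5-dimethylcyclohex-1-en-1-yl trifluoromethanesulfonate | O=S(=O)(OC1=CC[C@@H](Br)C(C)(C)C1)C(F)(F)F | intermediate
21 | B-(C6-alkyl)-9-borabicyclo[3.3.1]nonane of the core lactone, H7 cis to H20 | C(B1C2CCCC1CCC2)[C@H]3CC[C@@]45C(=O)O[C@@](C)(CC[C@H]4Br)[C@@H]35 | intermediate
22 | coupled C5=C21 alkene, (7R,10R,14S,18R,20S,23R) | C(C1=CC[C@@H](Br)C(C)(C)C1)[C@H]2CC[C@@]34C(=O)O[C@@](C)(CC[C@H]3Br)[C@@H]24 | intermediate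
23 | C21 acetoxymercurio C5 alcohol, OH and Hg trans-diaxial | O[C@@]1(C[C@H]2CC[C@@]34C(=O)O[C@@](C)(CC[C@H]3Br)[C@@H]24)[C@H]([Hg]OC(C)=O)C[C@@H](Br)C(C)(C)C1 | intermediate
24 | C5 tertiary alcohol, (5R,7R,10R,14S,18R,20S,23R) | O[C@@]1(C[C@H]2CC[C@@]34C(=O)O[C@@](C)(CC[C@H]3Br)[C@@H]24)CC[C@@H](Br)C(C)(C)C1 | intermediate
25 | CNP0133010.1 | CC(=O)O[C@@]1(C[C@H]2CC[C@@]34C(=O)O[C@@](C)(CC[C@H]3Br)[C@@H]24)CC[C@@H](Br)C(C)(C)C1 | target

## Step count and risks

Total step count: 16.

Longest linear sequence: 10 steps (1, 3, 4, 5, 6, 7, 8, 14, 15, 16).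

**Step 7 (most likely to fail).**
- Hydrogen abstraction may be slow because C14–H is β to the ketone.
- The peroxide may instead insert into the cyclopentanone (Baeyer–Villiger path).
- Hydroxyl rather than carboxylate transfer may stop at an open hydroxy acid, since the lactone is strained by its trans fusion to ring A.
- Either antipode of the manganese complex may be tried, because site and configuration are fixed by the substrate.

The fallback gives up the directed metal-oxo chemistry and sets out from 9. Methyl(trifluoromethyl)dioxirane (from 1,1,1-trifluoroacetone and KHSO5; CH2Cl2, −20 °C) inserts oxygen with retention into the only electron-rich tertiary C–H bond. C20–H is α to the ketone and C18–H is geminal to bromine, so C14–H is the expected site. The product is tert-butyl (3aR,4R,7S,7aS)-4-bromo-7-hydroxy-7-methyl-1-oxooctahydro-3aH-indene-3a-carboxylate F1. CF3CO2H in CH2Cl2 at 0 °C then removes the tert-butyl group and the syn-axial hydroxy acid lactonises, which comes back to the route at 11.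

**Step 3.**
- The weakly nucleophilic boryl diene may react too slowly with the trisubstituted dienophile at the temperatures where the chiral acid controls the face.
- Regio- and endo-selectivity may erode.
- The acid may protodeborylate the allylboronate product.

The fallback gives up catalyst control of absolute configuration and sets out from 2 and 5. Heating without catalyst (toluene, 110 °C, sealed tube, radical inhibitor) follows the established thermal cycloaddition mode of 1-dienylboronates with doubly activated alkenes. It should give the racemic endo adduct rac-6 F2. This is split by preparative SFC on a chiral phase and comes back to the route at 6.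

**Step 15.**
- Water has to attack C5 next to the axial methyl group on C25.
- The 1,4-relay from C23 may therefore give poor facial selectivity.
- Deoxymercuration back to the alkene may also compete.

The fallback replaces substrate control by reagent control and sets out from 22.
- A Shi epoxidation (KHSO5, K2CO3 buffer, MeCN/dimethoxymethane/H2O, 0 °C) is run with the L-sorbose-derived ketone 1,2:4,5-di-O-isopropylidene-β-L-erythro-2,3-hexodiulo-2,6-pyranose. This places oxygen on the face of the C23 bromine and gives the C5–C21 epoxide F3.
- LiI/AcOH in THF opens the epoxide at secondary C21 in the trans-diaxial sense to the C5-hydroxy C21-iodide F4.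
- Bu3SnH (1.05 equiv) with Et3B/air at −78 °C removes iodine much faster than the two bromines, which comes back to the route at 24.

## Further compounds

F1 | step 7 | tert-butyl (3aR,4R,7S,7aS)-4-bromo-7-hydroxy-7-methyl-1-oxooctahydro-3aH-indene-3a-carboxylate | O=C1CC[C@@]2(C(=O)OC(C)(C)C)[C@H](Br)CC[C@](C)(O)[C@@H]12
F2 | step 3 | rac-6 (both enantiomers of the endo adduct) | O=C1CC[C@@]2(C(=O)OC(C)(C)C)[C@@H](B3OC(C)(C)C(C)(C)O3)C=C[C@@H](C)[C@@H]12.O=C1CC[C@]2(C(=O)OC(C)(C)C)[C@H](B3OC(C)(C)C(C)(C)O3)C=C[C@H](C)[C@H]12
F3 | step 15 | C5–C21 epoxide of 22, oxygen cis to the C23 bromine | O1[C@@]2(C[C@H]3CC[C@@]45C(=O)O[C@@](C)(CC[C@H]4Br)[C@@H]35)[C@@H]1C[C@@H](Br)C(C)(C)C2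
F4 | step 15 | C5-hydroxy C21-iodide, trans-diaxial | O[C@@]1(C[C@H]2CC[C@@]34C(=O)O[C@@](C)(CC[C@H]3Br)[C@@H]24)[C@H](I)C[C@@H](Br)C(C)(C)C1
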